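**Retrosynthetic overview**

1. Enabling feature: the two peroxide oxygens of the 1,2-dioxine (ring D) sit 1,4 across the cyclohexene (ring C) at C1 and C6, with the C9=C10 double bond between them. That is the pattern of a singlet-oxygen [4+2] adduct of a cyclohexa-1,3-diene. This diene is cis-fused to the cyclobutane (ring B), and the eight carbons of rings B and C, methylated at every second position with the pyronyl (ring A) trans to the neighbouring ring-B methyl, map onto the eight sp2 carbons of an (E,Z,Z,E)-tetraene.
2. Key disconnections, in retro order: both C–O bonds (cycloaddition), the ring-fusion C2–C5 bond (6π, disrotatory), the C3–C4 bond (8π, conrotatory), then the central σ-bond between the two Z-alkenes of the tetraene (Stille coupling of Z-dienylstannane 12 with Z-dienyl iodide 14).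
3. Ring order: ring A first (triketide lactonisation and O-methylation, steps 1–3); rings B and C together and ring D last, all in step 9, which should turn two achiral acyclic dienes and O2 into the tricycle with six stereocentres.
4. Fragments: 12 from ethylpyrone 5 and Z-stannyl enal 9 (anti-carbomagnesiation of propargyl alcohol) by vinylogous aldol addition and E1cB elimination; 14 from tiglic aldehyde by α-iodo Wittig olefination.
5. Tetraene 15 is achiral, so step 9 gives the racemate; the single enantiomer is secured by chiral-phase chromatography in step 10.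

Key step: step 9

Remark: because 15 is achiral, 16, 17 and 18 are racemic and are drawn as the enantiomer that corresponds to the target; enolates, alkoxides and other conjugate acids or bases are treated as forms of the numbered compounds.

**Route**

Step 1
Reactants: 1 ethyl 2-methyl-3-oxopentanoate; 2 N-methoxy-N-methylpropanamide
Product: 3 ethyl 2,4-dimethyl-3,5-dioxoheptanoate
Conditions: NaH, THF, 0 °C; n-BuLi, −10 °C; then 2, −78 → 0 °C; aq. NH4Cl
Reagents that add atoms: none
Why: γ-acylation of a β-keto ester dianion (Claisen-type condensation), in which the more reactive terminal enolate carbon attacks the Weinreb amide and the chelated tetrahedral intermediate prevents over-addition; the stereocentres of 3 are lost in step 2.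

Step 2
Reactants: 3 ethyl 2,4-dimethyl-3,5-dioxoheptanoate
Product: 4 6-ethyl-4-hydroxy-3,5-dimethyl-2H-pyran-2-one
Conditions: DBU, toluene, 110 °C; then 1 M HCl
Reagents that add atoms: none
Why: base-mediated enol lactonisation of a 3,5-diketo ester (attack of the C5 enol oxygen on the ester) is the standard closure of 4-hydroxy-2-pyrones and is driven by formation of the conjugated pyrone.

Step 3
Reactants: 4 6-ethyl-4-hydroxy-3,5-dimethyl-2H-pyran-2-one
Product: 5 2-ethyl-6-methoxy-3,5-dimethyl-4H-pyran-4-one
Conditions: MeOTf, CH2Cl2, 0 → 23 °C; then aq. NaHCO3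
Reagents that add atoms: methyl trifluoromethanesulfonate, COS(=O)(=O)C(F)(F)F
Why: O-methylation of the neutral hydroxypyrone by a hard alkylating agent should occur at the lactone carbonyl oxygen, the most basic site, to give a 2-methoxy-4-hydroxypyrylium ion whose deprotonation leaves the α-methoxy-γ-pyrone rather than the 4-methoxy-α-pyrone that base-mediated methylation would give.

Step 4
Reactants: 6 prop-2-yn-1-ol
Product: 8 (Z)-2-methyl-3-(tributylstannyl)prop-2-en-1-ol, via magnesiacycle 7 (not isolated)
Conditions: MeMgBr (2.5 equiv), CuI (10 mol%), Et2O/THF, −10 → 23 °C; then Bu3SnCl, 0 → 23 °C; aq. NH4Cl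
Reagents that add atoms: methylmagnesium bromide, C[Mg]Br; tributyltin chloride, CCCC[Sn](Cl)(CCCC)CCCC
Why: copper-catalysed carbomagnesiation of the magnesium propargyl alkoxide is anti-selective because the alkoxide holds magnesium in a five-membered chelate, so methyl enters at C2 and the metal sits at C3 cis to CH2OH; stannylation of this alkenyl Grignard reagent with retention fixes the Z geometry of the later C4=C5 alkene of the tetraene.

Step 5
Reactants: 8 (Z)-2-methyl-3-(tributylstannyl)prop-2-en-1-ol
Product: 9 (Z)-2-methyl-3-(tributylstannyl)prop-2-enal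
Conditions: MnO2, CH2Cl2, 23 °C
Reagents that add atoms: none
Why: MnO2 oxidises the allylic alcohol selectively under neutral conditions that should leave the C–Sn bond and the Z geometry untouched (allylic oxidation).

Step 6
Reactants: 5 2-ethyl-6-methoxy-3,5-dimethyl-4H-pyran-4-one; 9 (Z)-2-methyl-3-(tributylstannyl)prop-2-enal
Product: 10 2-[(4Z)-3-hydroxy-4-methyl-5-(tributylstannyl)pent-4-en-2-yl]-6-methoxy-3,5-dimethyl-4H-pyran-4-one (mixture of diastereomers)
Conditions: LiN(SiMe3)2, THF, −78 °C; then 9, −78 °C; aq. NH4Cl
Reagents that add atoms: none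
Why: deprotonation of 5 occurs at the CH2 of the 6-ethyl group (vinylogous enolate of the γ-pyrone), and this carbon should add 1,2 to the enal at −78 °C (vinylogous aldol addition); both new stereocentres are erased in step 7, so their configuration does not matter.

Step 7
Reactants: 10 2-[(4Z)-3-hydroxy-4-methyl-5-(tributylstannyl)pent-4-en-2-yl]-6-methoxy-3,5-dimethyl-4H-pyran-4-one
Product: 12 2-methoxy-3,5-dimethyl-6-[(2E,4Z)-4-methyl-5-(tributylstannyl)penta-2,4-dien-2-yl]-4H-pyran-4-one, via allylic mesylate 11 (not isolated)
Conditions: MsCl, Et3N, CH2Cl2, 0 °C; then DBU, 23 °C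
Reagents that add atoms: none
Why: mesylation followed by DBU-induced E1cB elimination through the vinylogous pyrone enolate should give the conjugated diene with the thermodynamically preferred E geometry (pyronyl trans to the alkenyl chain) from either diastereomer of 10, while the Z-alkenylstannane is inert to the basic medium.

Step 8
Reactants: 13 (E)-2-methylbut-2-enal (tiglic aldehyde)
Product: 14 (2Z,4E)-2-iodo-4-methylhexa-2,4-diene
Conditions: EtPPh3Br, n-BuLi, THF, 23 °C; I2, −78 °C; NaN(SiMe3)2, −78 → −20 °C; then 13, −78 → 0 °C
Reagents that add atoms: ethyltriphenylphosphonium bromide, CC[P+](c1ccccc1)(c1ccccc1)c1ccccc1.[Br-]; iodine, II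
Why: Wittig olefination with the non-stabilised α-iodo ylide Ph3P=C(I)CH3 proceeds through the cis-oxaphosphetane and should place iodine cis to the dienyl residue (Z-iodoalkene), while the E geometry of the tiglic double bond is kept.

Step 9
Reactants: 12 2-methoxy-3,5-dimethyl-6-[(2E,4Z)-4-methyl-5-(tributylstannyl)penta-2,4-dien-2-yl]-4H-pyran-4-one; 14 (2Z,4E)-2-iodo-4-methylhexa-2,4-diene
Product: 18 racemic target endoperoxide, via tetraene 15 (not isolated), via cyclooctatriene 16 (not isolated), via bicyclooctadiene 17 (not isolated)
Conditions: PdCl2(MeCN)2 (5 mol%), DMF, 23 °C, dark, Ar; then CH2Cl2, tetraphenylporphyrin (1 mol%), O2, white LEDs, 0 °C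
Reagents that add atoms: dioxygen, O=O
Why: Stille coupling at the bond between the two Z-alkenes (retention at both) unveils the (2E,4Z,6Z,8E)-tetraene 15, which should close thermally by 8π-conrotatory electrocyclization to cyclooctatriene 16 and by 6π-disrotatory electrocyclization to the cis-fused bicyclo[4.2.0]octa-2,4-diene 17, whose ring-locked s-cis diene then takes up photosensitised singlet oxygen in a suprafacial [4+2] cycloaddition that closes the 1,2-dioxine ring last. The closest known reaction types are the cross-coupling-triggered 8π/6π cascade of (E,Z,Z,E)-tetraenes and the singlet-oxygen Diels–Alder reaction of cyclohexa-1,3-dienes, here run consecutively in one flask. Modes of closure: the transient eight-membered ring by conrotatory bond formation between the tetraene termini, the four- and six-membered rings together by disrotatory formation of the ring-fusion bond, and the dioxine ring by concerted formation of both C–O bonds on one face of the diene. Stereocontrol: conrotation of the E,Z,Z,E tetraene places the two outside groups (pyronyl on the quaternary cyclobutane carbon, methyl on the neighbouring CH) trans; disrotation gives the cis ring fusion and is expected to favour the conformer that puts the flat pyronyl and a hydrogen, not two methyl groups, on the concave face; singlet oxygen should add to the convex diene face anti to the cyclobutane and its endo pyronyl group, which sets both C–O centres, so that all six centres arise in the relative configuration of the target (racemic, since 15 is achiral). The step needs retention of both Z geometries (mild ligand-free coupling in the dark), preference of singlet oxygen for the cisoid diene over ene reaction at the trisubstituted alkenes (cisoid dienes react far faster) and survival of the O–O bond, for which the phosphine-free, copper-free medium and 0 °C are chosen.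

Step 10
Reactants: 18 racemic target endoperoxide
Product: 19 target endoperoxide (single enantiomer)
Conditions: preparative chiral-phase SFC, immobilised amylose tris(3,5-dimethylphenylcarbamate), CO2/MeOH, 25 °C
Reagents that add atoms: none
Why: chromatographic resolution on a chiral stationary phase separates the two enantiomers without touching any stereocentre, and the enantiomer with the target configuration is assigned by comparing its optical rotation and ECD spectrum with calculated data.

**Compound list**

1 | ethyl 2-methyl-3-oxopentanoate | CCOC(=O)C(C)C(=O)CC | starting material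
2 | N-methoxy-N-methylpropanamide | CCC(=O)N(C)OC | starting material
3 | ethyl 2,4-dimethyl-3,5-dioxoheptanoate (stereoisomer and tautomer mixture) | CCOC(=O)C(C)C(=O)C(C)C(=O)CC | intermediate
4 | 6-ethyl-4-hydroxy-3,5-dimethyl-2H-pyran-2-one | CCC1=C(C)C(O)=C(C)C(=O)O1 | intermediate
5 | 2-ethyl-6-methoxy-3,5-dimethyl-4H-pyran-4-one | CCc1oc(OC)c(C)c(=O)c1C | intermediate
6 | prop-2-yn-1-ol (propargyl alcohol) | C#CCO | starting material
7 | 4-methyl-2,5-dihydro-1,2-oxamagnesole, the chelated alkenylmagnesium alkoxide; not isolated | CC1=C[Mg]OC1 | intermediate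
8 | (Z)-2-methyl-3-(tributylstannyl)prop-2-en-1-ol (tin cis to CH2OH) | CCCC[Sn](CCCC)(CCCC)/C=C(/C)CO | intermediate
9 | (Z)-2-methyl-3-(tributylstannyl)prop-2-enal (tin cis to CHO) | CCCC[Sn](CCCC)(CCCC)/C=C(/C)C=O | intermediate
10 | 2-[(4Z)-3-hydroxy-4-methyl-5-(tributylstannyl)pent-4-en-2-yl]-6-methoxy-3,5-dimethyl-4H-pyran-4-one (diastereomer mixture, racemic) | COc1oc(C(C)C(O)/C(C)=C\[Sn](CCCC)(CCCC)CCCC)c(C)c(=O)c1C | intermediate
11 | methanesulfonate of 10; not isolated | COc1oc(C(C)C(OS(C)(=O)=O)/C(C)=C\[Sn](CCCC)(CCCC)CCCC)c(C)c(=O)c1C | intermediate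
12 | 2-methoxy-3,5-dimethyl-6-[(2E,4Z)-4-methyl-5-(tributylstannyl)penta-2,4-dien-2-yl]-4H-pyran-4-one | COc1oc(/C(C)=C/C(C)=C\[Sn](CCCC)(CCCC)CCCC)c(C)c(=O)c1C | intermediate
13 | (E)-2-methylbut-2-enal (tiglic aldehyde) | C/C=C(\C)C=O | starting material
14 | (2Z,4E)-2-iodo-4-methylhexa-2,4-diene (iodine cis to C4) | C/C=C(\C)/C=C(/C)I | intermediate
15 | 2-methoxy-3,5-dimethyl-6-[(2E,4Z,6Z,8E)-4,6,8-trimethyldeca-2,4,6,8-tetraen-2-yl]-4H-pyran-4-one; not isolated | COc1oc(/C(C)=C/C(C)=C\C(C)=C/C(C)=C/C)c(C)c(=O)c1C | intermediate
16 | 2-methoxy-3,5-dimethyl-6-(1,3,5,7,8-pentamethylcycloocta-2,4,6-trien-1-yl)-4H-pyran-4-one, pyronyl trans to the 8-methyl; racemic; not isolated | COc1oc([C@]2(C)/C=C(C)\C=C(C)/C=C(C)\[C@H]2C)c(C)c(=O)c1C | intermediate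
17 | 2-methoxy-3,5-dimethyl-6-(1,3,5,7,8-pentamethylbicyclo[4.2.0]octa-2,4-dien-7-yl)-4H-pyran-4-one, cis-fused, pyronyl on the concave face, 1-, 7- and 8-methyls on the convex face; racemic; not isolated | COc1oc([C@@]2(C)[C@H](C)[C@@]3(C)C=C(C)C=C(C)[C@@H]23)c(C)c(=O)c1C | intermediate
18 | racemic 2-methoxy-3,5-dimethyl-6-(1,3,4,5,10-pentamethyl-7,8-dioxatricyclo[4.2.2.0(2,5)]dec-9-en-3-yl)-4H-pyran-4-one, relative configuration as in 19 (drawn as the target enantiomer) | COc1oc([C@@]2(C)[C@H](C)[C@@]3(C)[C@@H]4OO[C@@](C)(C=C4C)[C@@H]23)c(C)c(=O)c1C | intermediate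
19 | 2-methoxy-3,5-dimethyl-6-(1,3,4,5,10-pentamethyl-7,8-dioxatricyclo[4.2.2.0(2,5)]dec-9-en-3-yl)-4H-pyran-4-one, single enantiomer: cis-fused cyclobutane, pyronyl on the concave face, methyls at C3, C4 and C5 on the convex face, peroxide bridge anti to the cyclobutane, absolute configuration as in the SMILES | COc1oc([C@@]2(C)[C@H](C)[C@@]3(C)[C@@H]4OO[C@@](C)(C=C4C)[C@@H]23)c(C)c(=O)c1C | target

**Step count and risks**

Total step count: 10. Longest linear sequence: 7 steps (1, 2, 3, 6, 7, 9, 10).

Steps most likely to fail:

1. Step 9. Transmetalation at the hindered junction of two Z-alkenes may be slow, so that Z-to-E isomerisation and homocoupling compete. In the one-flask oxygenation, palladium and tin residues may quench the sensitiser or cleave the new O–O bond reductively. Fallback (sets out from 12 and 14, returns at 18): the polarity of the union is reversed and the oxygenation is run as a separate, metal-free operation. Iododestannylation of 12 (I2, CH2Cl2, 0 °C, retention) gives 2-[(2E,4Z)-5-iodo-4-methylpenta-2,4-dien-2-yl]-6-methoxy-3,5-dimethyl-4H-pyran-4-one F1. Iodine–lithium exchange on 14 (t-BuLi, Et2O, −78 °C) and borylation with 2-isopropoxy-4,4,5,5-tetramethyl-1,3,2-dioxaborolane gives 4,4,5,5-tetramethyl-2-[(2E,4E)-4-methylhexa-2,4-dien-2-yl]-1,3,2-dioxaborolane F2 (boron cis to C4, the same geometry as in 14). Suzuki–Miyaura coupling of F1 and F2 (PdCl2(dppf), K3PO4, DMF/H2O, 23 °C) should give 15 and, through 16, the bicyclooctadiene 17. This is isolated and purified, then photooxygenated (tetraphenylporphyrin, O2, visible light, CH2Cl2, 0 °C) to 18.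

2. Step 7. Geometric control may be lost in the E1cB elimination (formation of the 2Z isomer), and the Z-alkenylstannane may undergo protodestannylation during mesylation or chromatography. Fallback (sets out from 5 and 9, returns at 12): the C=C bond is made by phosphonate olefination instead of elimination. Bromination of the lithium enolate of 5 (LiN(SiMe3)2, THF, −78 °C; CBr4) gives 2-(1-bromoethyl)-6-methoxy-3,5-dimethyl-4H-pyran-4-one F3. A Michaelis–Arbuzov reaction with P(OEt)3 gives diethyl [1-(6-methoxy-3,5-dimethyl-4-oxo-4H-pyran-2-yl)ethyl]phosphonate F4. Horner–Wadsworth–Emmons olefination of F4 with 9 (NaH, THF, 0 °C) should give 12 directly, with E selectivity from the stabilised phosphonate carbanion and no sulfonylating or acidic stage.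

3. Step 8. Z selectivity may erode and conversion may be low in the α-iodo Wittig olefination of an α-branched enal, and the volatile product may be lost on concentration. Fallback (sets out from 13, returns at 14): the geometry is set by site-selective cross-coupling of a gem-dibromide. Corey–Fuchs dibromo-olefination of 13 (CBr4, PPh3, CH2Cl2, 0 °C) gives (3E)-1,1-dibromo-3-methylpenta-1,3-diene F5. Negishi monomethylation (MeZnCl, PdCl2(DPEphos), THF, 0 → 23 °C) replaces the less hindered bromine trans to the dienyl residue and gives (2Z,4E)-2-bromo-4-methylhexa-2,4-diene F6. Bromine–lithium exchange (t-BuLi, Et2O, −78 °C) and quenching with I2 gives 14 with retention.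

Further compounds
F1 | step 9 | 2-[(2E,4Z)-5-iodo-4-methylpenta-2,4-dien-2-yl]-6-methoxy-3,5-dimethyl-4H-pyran-4-one | COc1oc(/C(C)=C/C(C)=C\I)c(C)c(=O)c1C
F2 | step 9 | 4,4,5,5-tetramethyl-2-[(2E,4E)-4-methylhexa-2,4-dien-2-yl]-1,3,2-dioxaborolane (boron cis to C4) | C/C=C(\C)/C=C(/C)B1OC(C)(C)C(C)(C)O1
F3 | step 7 | 2-(1-bromoethyl)-6-methoxy-3,5-dimethyl-4H-pyran-4-one (racemic) | COc1oc(C(C)Br)c(C)c(=O)c1C
F4 | step 7 | diethyl [1-(6-methoxy-3,5-dimethyl-4-oxo-4H-pyran-2-yl)ethyl]phosphonate (racemic) | CCOP(=O)(OCC)C(C)c1oc(OC)c(C)c(=O)c1C
F5 | step 8 | (3E)-1,1-dibromo-3-methylpenta-1,3-diene | C/C=C(\C)C=C(Br)Br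
F6 | step 8 | (2Z,4E)-2-bromo-4-methylhexa-2,4-diene | C/C=C(\C)/C=C(/C)Br
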